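The numbers in the tables are calculated from invented constants.

The solution in the flask cannot hold 0.30 M of solid substrate as dissolved substrate if saturation lies lower, so hold the charge against what the solution and the coupling partner between them can take up.

- south-west: solid substrate 0.15 M; coupling partner 0.39 M; run made earlier
- flask: solid substrate 0.30 M; coupling partner 0.390 M; time 15 h

- south-west (time / h: target / %, dissolved substrate / %): 0.250: 10.4, 25.5; 0.500: 26.2, 37.7; 1.33: 50.8, 46.8; 3.00: 55.9, 42.8

(readings scatter by 0.5 percentage points)

1. how much target there is at 15 h, in percent of the solid substrate charged
2. concentration of dissolved substrate in solution at 15 h, in percent of saturation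

- percent here means solid substrate units held: one side product counts as two
- solid substrate is a solid; its amount is given per volume of the solution
- steps that have been proposed: dissolved substrate + coupling partner -> target; solid substrate <-> dissolved substrate; coupling partner -> decomposed reagent; solid substrate + target -> side product
- at the start none of the solid substrate is in solution
- dissolved substrate means what is dissolved; the solid is not counted in it

The south-west run gives a reading of both capacities. Dissolved substrate plus target rises at 0.215 M h⁻¹ over the first interval and 0.168 M h⁻¹ over the second. Carried straight to zero flux, these readings put saturation near 0.148 M. Target goes from 50.8% to 55.9% over the last interval of that run, so I take its last reading, 0.0839 M, as about what this charge of partner yields. For the flask that gives 1.30, the surplus number, the solid charged over what solution and partner can take up. This lies above one, so at 15 h in the flask I expect solid beside target, 100 percent of saturation and target ending below 28.0%. One number is not enough for how far below: the shortfall of 1.3 percentage points at the last south-west reading, against a scatter of 0.5 points, gives no firm rate.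

The forecast said 18% (11% to 27%) and 100% of saturation: “That solid then eats target for 12 h”.

The flask gives 6.92% of target and 100% of saturation. In the flask, target's half-life by loss to solid, with solid as charged, is 1.3 h, shorter than the 15 h. With the surplus number at 1.30, the flask holds 11.9% of its charge as solid at 15.0 h.

    dissolved substrate + coupling partner → target (k = 0.00280 M⁻¹ s⁻¹)
    solid substrate ⇌ dissolved substrate, rate k2*(cs2 - [dissolved substrate]) while solid is left; crystals form when [dissolved substrate] > cs2 (solubility = 0.110 M, k = 7.20 × 10⁻⁴ s⁻¹)
    coupling partner → decomposed reagent (k = 4.40 × 10⁻⁴ s⁻¹)
    solid substrate + target → side product (k = 4.80 × 10⁻⁴ M⁻¹ s⁻¹)

In a neighbour flask with 0.18 M of solid substrate and the other charges and the time unchanged, the surplus number is 0.776, below one, so I reckon target there near 46.6%. That neighbour flask gives 45.9%, with solid at 0% at 15.0 h.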